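**Plan**

1. The retrosynthesis cuts O3–C2 last. Before that it cuts C6–O7, C5–C1 and C4–O3 in one operation. This leaves 3,4-dimethoxycinnamaldehyde (C4–C5–C6) and a 1-aryl-1,3-dihydroxyacetone (C8–C1–C2) made from vanillin.
2. Enabling feature: in the 3,7-dioxabicyclo[3.3.0]octane core, C8, C1 and C2 all carry oxygen, and both the tertiary C1–OH and the ring oxygen O7 sit β to C4. The bicycle is therefore a hidden oxa-Michael/aldol adduct of an enal, and the C2–OH arm can trap C4 as a lactol.
3. Forward order: ring B (O7, C8, C1, C5, C6) forms first, and ring A (O3, C2, C1, C5, C4) closes as a lactol in the same flask. C4 is then reduced to CH2OH and ring A is closed again at C2.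
4. Stereochemistry: C6 comes from the aminocatalyst. C5 and C1 are relayed from C6 through trans substitution and the compulsory cis ring fusion.
5. C2 is set last by a stereoconvergent closure through a p-quinone methide. Only the free para-phenol ring on C2 can form one, so the veratryl-bearing C6 is left alone.

Key step: step 4

Remark: the labels C1–C8, O3 and O7 are those of the bicyclic core of the target and are used for all intermediates. C1 is the carbinol bridgehead, C2 is guaiacyl-bearing, C5 is the CH bridgehead and C6 is veratryl-bearing. The target SMILES reads as (1S,2R,5R,6S), with both aryl groups exo, that is, cis to C1–OH and C5–H.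

**Route**

Step 1
Reactants: 1 vanillin
Product: 2 4-(tert-butyldimethylsilyloxy)-3-methoxybenzaldehyde
Conditions: TBSCl, imidazole, DMF, rt
Reagents that add atoms: tert-butyldimethylsilyl chloride, CC(C)(C)[Si](C)(C)Cl
Why: Imidazole-promoted O-silylation of a phenol masks the acidic OH for the organolithium step and keeps the ring electron-rich.

Step 2
Reactants: 2 4-(tert-butyldimethylsilyloxy)-3-methoxybenzaldehyde, 3 2-bromoprop-2-en-1-ol
Product: 5 rac-1-[4-(tert-butyldimethylsilyloxy)-3-methoxyphenyl]-2-methylidenepropane-1,3-diol, via dilithio reagent 4 (not isolated)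
Conditions: 3, t-BuLi (3 equiv), Et2O, −78 to 0 °C; then 2, −78 °C; H2O
Reagents that add atoms: none
Why: Deprotonation and bromine–lithium exchange give a vinyllithium alkoxide that cannot β-eliminate and adds 1,2 to the aldehyde; C2 is made racemic on purpose because step 7 resets it.

Step 3
Reactants: 5 rac-1-[4-(tert-butyldimethylsilyloxy)-3-methoxyphenyl]-2-methylidenepropane-1,3-diol
Product: 7 rac-1-[4-(tert-butyldimethylsilyloxy)-3-methoxyphenyl]-1,3-dihydroxypropan-2-one, via ozonide 6 (not isolated)
Conditions: O3, CH2Cl2, −78 °C (Sudan III end point); Me2S, −78 °C to rt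
Reagents that add atoms: ozone, [O-][O+]=O
Why: Ozonolysis with reductive work-up should cleave the 1,1-disubstituted alkene well before the arene when ozone is dosed to an indicator end point, and the neutral work-up spares the labile α-ketol, which is used without storage.

Step 4
Reactants: 7 rac-1-[4-(tert-butyldimethylsilyloxy)-3-methoxyphenyl]-1,3-dihydroxypropan-2-one, 8 (E)-3-(3,4-dimethoxyphenyl)prop-2-enal
Product: 10 (1S,5R,6S)-2-[4-(tert-butyldimethylsilyloxy)-3-methoxyphenyl]-6-(3,4-dimethoxyphenyl)-3,7-dioxabicyclo[3.3.0]octane-1,4-diol (epimers at C2 and C4), via hydroxy aldehyde 9 (not isolated)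
Conditions: (S)-2-[diphenyl(trimethylsilyloxy)methyl]pyrrolidine (20 mol %), PhCO2H (20 mol %), CHCl3, rt
Reagents that add atoms: none
Why: Condensation of 8 with the (S)-amine gives an E, s-trans iminium ion with one face covered by the CPh2OTMS group, so the primary C8–OH of 7 adds to C6 from the open face and sets C6 as S (intermolecular oxa-Michael step, O7–C6). The resulting enamine attacks the C1 ketone in a 5-(enolexo)-exo-trig aldol closure of ring B (C5–C1), C4 takes the position trans to the C6 aryl group (C5 R), and hydrolysis releases 9. Ring A closes by 5-exo-trig hemiacetalisation of C2–OH on C4; only the C1 epimer with the carbinol arm cis to the formyl group can do this, and because the oxa-Michael and aldol steps are reversible under amine/acid catalysis the manifold should drain into the cis-fused bicycle, which fixes C1 as S and blocks loss of water from the aldol. The closest known reaction type is the secondary-amine-catalysed oxa-Michael/aldol/hemiacetalisation domino of dihydroxyacetone with enals, which gives 3,7-dioxabicyclo[3.3.0]octane-1,4-diols. The step needs the primary rather than the secondary benzylic hydroxyl of 7 to be the Michael donor, which the lower steric demand of C8–OH should secure, and it needs the α-ketol of 7 not to shift, which the buffered conditions at rt favour. C2 (from racemic 7) and the anomeric C4 are left as mixtures on purpose, since C4 becomes CH2 in step 5 and C2 is reset in step 7.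

Step 5
Reactants: 10 bicyclic lactol (epimers at C2 and C4)
Product: 11 (3S,4R,5S)-3-{[4-(tert-butyldimethylsilyloxy)-3-methoxyphenyl](hydroxy)methyl}-5-(3,4-dimethoxyphenyl)-4-(hydroxymethyl)oxolan-3-ol (epimers at the carbinol carbon C2)
Conditions: NaBH4, EtOH/THF, 0 °C
Reagents that add atoms: none
Why: Borohydride reduces the lactol through its open hydroxy aldehyde tautomer, which turns C4 into CH2OH and removes the anomeric mixture; fast reduction at 0 °C should outrun retro-aldol or β-elimination, and C1, C5 and C6 are not touched.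

Step 6
Reactants: 11 silyl tetraol (C2 epimers)
Product: 12 (3S,4R,5S)-5-(3,4-dimethoxyphenyl)-3-[hydroxy(4-hydroxy-3-methoxyphenyl)methyl]-4-(hydroxymethyl)oxolan-3-ol (C2 epimers)
Conditions: TBAF, AcOH, THF, 0 °C
Reagents that add atoms: none
Why: Buffered fluoride cleavage of the aryl silyl ether frees the para-phenol that the last step needs, and the acetic acid keeps the medium from turning basic toward the β-hydroxy ether array.

Step 7
Reactants: 12 phenolic tetraol (C2 epimers)
Product: 14 (1S,2R,5R,6S)-6-(3,4-dimethoxyphenyl)-2-(4-hydroxy-3-methoxyphenyl)-3,7-dioxabicyclo[3.3.0]octan-1-ol (target), via quinone methide 13 (not isolated)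
Conditions: (PhO)2P(O)OH (10 mol %), 4 Å MS, MeCN/CH2Cl2 (high dilution), 0 °C to rt
Reagents that add atoms: none
Why: Weak Brønsted acid dehydrates the p-hydroxybenzyl alcohol to the planar p-quinone methide 13, on which both C2 epimers converge, and C4–OH adds in a 5-exo-trig oxa-1,6-addition; A1,3 strain should place the small C1–OH in the quinone methide plane so that O3 arrives from the C5 side and the aryl group ends cis to C1–OH (2R, exo), while the veratryl ether at C6 cannot form a quinone methide and should survive the weak acid.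

**Compound list**

1 | vanillin | COc1cc(C=O)ccc1O | starting material
2 | 4-(tert-butyldimethylsilyloxy)-3-methoxybenzaldehyde | COc1cc(C=O)ccc1O[Si](C)(C)C(C)(C)C | intermediate
3 | 2-bromoprop-2-en-1-ol | OCC(Br)=C | starting material
4 | lithium 2-lithioprop-2-en-1-olate | [Li]OCC([Li])=C | intermediate
5 | rac-1-[4-(tert-butyldimethylsilyloxy)-3-methoxyphenyl]-2-methylidenepropane-1,3-diol | COc1cc(C(O)C(=C)CO)ccc1O[Si](C)(C)C(C)(C)C | intermediate
6 | 1,2,4-trioxolane (ozonide) of 5 | COc1cc(C(O)C2(CO)OCOO2)ccc1O[Si](C)(C)C(C)(C)C | intermediate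
7 | rac-1-[4-(tert-butyldimethylsilyloxy)-3-methoxyphenyl]-1,3-dihydroxypropan-2-one | COc1cc(C(O)C(=O)CO)ccc1O[Si](C)(C)C(C)(C)C | intermediate
8 | (E)-3-(3,4-dimethoxyphenyl)prop-2-enal | COc1ccc(/C=C/C=O)cc1OC | starting material
9 | (2S,3R,4S)-4-{[4-(tert-butyldimethylsilyloxy)-3-methoxyphenyl](hydroxy)methyl}-2-(3,4-dimethoxyphenyl)-4-hydroxyoxolane-3-carbaldehyde (C2 epimers) | COc1cc(C(O)[C@@]2(O)CO[C@H](c3ccc(OC)c(OC)c3)[C@H]2C=O)ccc1O[Si](C)(C)C(C)(C)C | intermediate
10 | (1S,5R,6S)-2-[4-(tert-butyldimethylsilyloxy)-3-methoxyphenyl]-6-(3,4-dimethoxyphenyl)-3,7-dioxabicyclo[3.3.0]octane-1,4-diol (epimers at C2 and C4) | COc1cc(C2OC(O)[C@@H]3[C@@H](c4ccc(OC)c(OC)c4)OC[C@]23O)ccc1O[Si](C)(C)C(C)(C)C | intermediate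
11 | (3S,4R,5S)-3-{[4-(tert-butyldimethylsilyloxy)-3-methoxyphenyl](hydroxy)methyl}-5-(3,4-dimethoxyphenyl)-4-(hydroxymethyl)oxolan-3-ol (C2 epimers) | COc1cc(C(O)[C@@]2(O)CO[C@H](c3ccc(OC)c(OC)c3)[C@H]2CO)ccc1O[Si](C)(C)C(C)(C)C | intermediate
12 | (3S,4R,5S)-5-(3,4-dimethoxyphenyl)-3-[hydroxy(4-hydroxy-3-methoxyphenyl)methyl]-4-(hydroxymethyl)oxolan-3-ol (C2 epimers) | COc1cc(C(O)[C@@]2(O)CO[C@H](c3ccc(OC)c(OC)c3)[C@H]2CO)ccc1O | intermediate
13 | p-quinone methide of 12 (4-alkylidene-2-methoxycyclohexa-2,5-dienone; C1, C5 and C6 as in 12) | COC1=CC(=C[C@@]2(O)CO[C@H](c3ccc(OC)c(OC)c3)[C@H]2CO)C=CC1=O | intermediate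
14 | (1S,2R,5R,6S)-6-(3,4-dimethoxyphenyl)-2-(4-hydroxy-3-methoxyphenyl)-3,7-dioxabicyclo[3.3.0]octan-1-ol | COc1cc([C@H]2OC[C@@H]3[C@@H](c4ccc(OC)c(OC)c4)OC[C@]23O)ccc1O | target

**Step count**

Total step count: 7. Longest linear sequence: 7 (1 to 14); 3 and 8 enter as purchased materials.

**Steps most likely to fail**

Step 4 (key step). Several things may go wrong:
- Addition of an aliphatic alcohol to the iminium ion of an electron-rich cinnamaldehyde may be slow and reversible.
- The secondary benzylic hydroxyl of 7 may compete as the Michael donor.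
- The α-ketol of 7 may shift under amine/acid catalysis.
- The aldol may lose water if lactol closure lags for one C2 epimer.

The fallback sets out from 2 and comes back at 10. It makes the C6–O7 bond irreversibly before any C–C bond. Veratraldehyde is allylated with the Ipc2B(allyl) antipode that delivers (S)-1-(3,4-dimethoxyphenyl)but-3-en-1-ol F1. Williamson etherification with 2,3-dibromopropene (NaH, THF) gives the (S)-2-bromoallyl ether F2. Bromine–lithium exchange (t-BuLi, Et2O, −78 °C) and addition to 2 give the bis-alkene carbinol F3 as C2 epimers. Double ozonolysis (O3, then Me2S) gives the keto aldehyde F4, which is the formal oxa-Michael adduct of 7 and 8. Pyrrolidine/AcOH then closes ring B by the same 5-(enolexo) aldol and ring A by hemiacetalisation, now under substrate control from C6, to give 10.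

Step 7. Facial selectivity in the capture of the quinone methide may be poor. A 1,2-shift from C1 to C2 (semipinacol) may compete, and so may intermolecular phenol attack.

The fallback sets out from 11 and comes back at 14. It closes ring A in the opposite sense, forming O3–C4 by substitution at the primary carbon, so C2 is never ionised. The C2 epimers of 11 are separated. The (2R)-epimer is sulfonylated selectively at the primary hydroxyl (MsCl, collidine, CH2Cl2, −20 °C) to the primary mesylate F5. NaH in THF closes the ring by 5-exo-tet displacement with retention at C2 and gives the silyl ether of the target F6, and TBAF gives 14. The (2S)-epimer is recycled by benzylic oxidation (MnO2) to the aryl ketone F7 and reduction with NaBH4 back to 11.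

Step 3. Ozone may attack the electron-rich arene, and the product may drift by acyloin shift toward the aryl ketone on handling.

The fallback sets out from 2 and comes back at 7. It builds the C2–C1 bond directly without an oxidant. A tertiary amine mediates the decarboxylative addition of lithium 3-hydroxypyruvate to aldehyde 2 (N-methylmorpholine, THF/H2O, rt), and the crude solution of 7 is taken straight into step 4.

**Further compounds**

F1 | step 4 | (S)-1-(3,4-dimethoxyphenyl)but-3-en-1-ol | O[C@H](c1ccc(OC)c(OC)c1)CC=C
F2 | step 4 | (S)-4-[1-(2-bromoprop-2-enyloxy)but-3-enyl]-1,2-dimethoxybenzene | C=C(Br)CO[C@H](c1ccc(OC)c(OC)c1)CC=C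
F3 | step 4 | 1-[4-(tert-butyldimethylsilyloxy)-3-methoxyphenyl]-2-{[(S)-1-(3,4-dimethoxyphenyl)but-3-enyloxy]methyl}prop-2-en-1-ol (C2 epimers) | COc1cc(C(O)C(=C)CO[C@H](c2ccc(OC)c(OC)c2)CC=C)ccc1O[Si](C)(C)C(C)(C)C
F4 | step 4 | (S)-3-{3-[4-(tert-butyldimethylsilyloxy)-3-methoxyphenyl]-3-hydroxy-2-oxopropoxy}-3-(3,4-dimethoxyphenyl)propanal (C2 epimers) | COc1cc(C(O)C(=O)CO[C@H](c2ccc(OC)c(OC)c2)CC=O)ccc1O[Si](C)(C)C(C)(C)C
F5 | step 7 | primary (C4) methanesulfonate of the (2R)-epimer of 11 | COc1cc([C@@H](O)[C@@]2(O)CO[C@H](c3ccc(OC)c(OC)c3)[C@H]2COS(C)(=O)=O)ccc1O[Si](C)(C)C(C)(C)C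
F6 | step 7 | tert-butyldimethylsilyl ether of 14 | COc1cc([C@H]2OC[C@@H]3[C@@H](c4ccc(OC)c(OC)c4)OC[C@]23O)ccc1O[Si](C)(C)C(C)(C)C
F7 | step 7 | aryl ketone from benzylic oxidation of 11 at C2 | COc1cc(C(=O)[C@@]2(O)CO[C@H](c3ccc(OC)c(OC)c3)[C@H]2CO)ccc1O[Si](C)(C)C(C)(C)C
F0 | step 3 | none | none
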